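**Retrosynthetic overview**

1. Target 23 ⇐ MOM removal and oxidation of the C4 carbinol ⇐ 8-prenylated chroman-4-ol 21. Ring C is the last ring formed.
2. 21 ⇐ acyclic (1S,3S)-1,3-diol 16 in one flask by aryne cine-cyclisation/prenylation, which forms the O1–C8a bond (closing ring C) and the C8–prenyl bond together.
3. Enabling feature: ring A carries O1 on C8a, a prenyl group on C8 and oxygen on C7 on three adjacent carbons. This is the nucleophile/electrophile/alkoxy pattern of a 3-alkoxyaryne (C8=C8a, from a C8 fluorine and the C8a hydrogen), and the C2 oxygen, tethered through C3–C4 to C4a, can reach only C8a.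
4. 16 ⇐ double asymmetric transfer hydrogenation of 1,3-diketone 13 (sets C2) ⇐ Claisen condensation of ring-A methyl ketone 12 with chromene ester 6.
5. 12 ⇐ 3-fluoro-4-hydroxyacetophenone (regiospecific Claisen prenylation at the only free ortho position). 6 ⇐ methyl 4-hydroxybenzoate (chromene pyran ring formed first, step 2).

Key step: step 9

Remark: the single stereocentre of the target (C2) is read as S, and the target is named below by its systematic name. Flavanone numbering (O1, C2, C3, C4, C4a, C5–C8, C8a) is used for these atoms throughout, also in open-chain precursors. The C4 carbinol configuration of 16 and 21 is irrelevant to the target because step 10 erases it.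

**Route**

Step 1
Reactants: 1 methyl 4-hydroxybenzoate; 2 3-chloro-3-methylbut-1-yne
Product: 3 methyl 4-[(2-methylbut-3-yn-2-yl)oxy]benzoate
Conditions: DBU, CuCl2·2H2O (cat.), MeCN, 0 °C → rt
Reagents that add atoms: none
Why: Copper-catalysed O-alkylation of a phenol with a tertiary propargylic chloride (Williamson-type etherification via a copper acetylide) is the standard entry to aryl 1,1-dimethylpropargyl ethers and tolerates the ester.

Step 2
Reactants: 3 methyl 4-[(2-methylbut-3-yn-2-yl)oxy]benzoate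
Product: 6 methyl 2,2-dimethyl-2H-chromene-6-carboxylate, via allenylphenol 4 (not isolated), via ortho-quinone methide 5 (not isolated)
Conditions: PhNEt2, 190 °C
Reagents that add atoms: none
Why: Thermal aryl propargyl ether Claisen rearrangement, 1,5-hydrogen shift and oxa-6π electrocyclisation should give the 2,2-dimethylchromene, the two ortho positions of the symmetric arene being equivalent.

Step 3
Reactants: 7 1-(3-fluoro-4-hydroxyphenyl)ethan-1-one; 2 3-chloro-3-methylbut-1-yne
Product: 8 1-{3-fluoro-4-[(2-methylbut-3-yn-2-yl)oxy]phenyl}ethan-1-one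
Conditions: DBU, CuCl2·2H2O (cat.), MeCN, 0 °C → rt
Reagents that add atoms: none
Why: The same copper-catalysed O-propargylation as in step 1 should work on this more hindered, more acidic phenol, with the ketone and aryl fluoride as spectators.

Step 4
Reactants: 8 1-{3-fluoro-4-[(2-methylbut-3-yn-2-yl)oxy]phenyl}ethan-1-one
Product: 9 1-{3-fluoro-4-[(2-methylbut-3-en-2-yl)oxy]phenyl}ethan-1-one
Conditions: H2 (1 atm), Lindlar catalyst, quinoline, EtOAc, rt
Reagents that add atoms: none
Why: Lindlar semihydrogenation of a terminal alkyne should stop at the alkene and leave the aryl ketone and the C–F bond untouched.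

Step 5
Reactants: 9 1-{3-fluoro-4-[(2-methylbut-3-en-2-yl)oxy]phenyl}ethan-1-one
Product: 11 1-[3-fluoro-4-hydroxy-5-(3-methylbut-2-en-1-yl)phenyl]ethan-1-one, via ortho-dienone 10 (not isolated)
Conditions: o-xylene, 140 °C
Reagents that add atoms: none
Why: Aromatic Claisen rearrangement of the 1,1-dimethylallyl ether delivers the linear prenyl group by [3,3] transposition to the only ortho position that can re-aromatise, since the other ortho carbon bears fluorine and the para position bears the acetyl group.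

Step 6
Reactants: 11 1-[3-fluoro-4-hydroxy-5-(3-methylbut-2-en-1-yl)phenyl]ethan-1-one
Product: 12 1-[3-fluoro-4-(methoxymethoxy)-5-(3-methylbut-2-en-1-yl)phenyl]ethan-1-one
Conditions: MOMCl, i-Pr2NEt, CH2Cl2, 0 °C → rt
Reagents that add atoms: chloromethyl methyl ether (MOMCl), COCCl
Why: O-Alkylation of the phenol gives a base-stable MOM ether that later acts as the aryne-polarising and lithium-chelating group in step 9.

Step 7
Reactants: 12 1-[3-fluoro-4-(methoxymethoxy)-5-(3-methylbut-2-en-1-yl)phenyl]ethan-1-one; 6 methyl 2,2-dimethyl-2H-chromene-6-carboxylate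
Product: 13 1-(2,2-dimethyl-2H-chromen-6-yl)-3-[3-fluoro-4-(methoxymethoxy)-5-(3-methylbut-2-en-1-yl)phenyl]propane-1,3-dione
Conditions: NaH, THF, 65 °C; then 1 M HCl, 0 °C
Reagents that add atoms: none
Why: Crossed Claisen condensation of a methyl ketone enolate with a non-enolisable aryl ester is driven to the 1,3-diketone by irreversible formation of the diketonate.

Step 8
Reactants: 13 1-(2,2-dimethyl-2H-chromen-6-yl)-3-[3-fluoro-4-(methoxymethoxy)-5-(3-methylbut-2-en-1-yl)phenyl]propane-1,3-dione
Product: 16 (1S,3S)-1-(2,2-dimethyl-2H-chromen-6-yl)-3-[3-fluoro-4-(methoxymethoxy)-5-(3-methylbut-2-en-1-yl)phenyl]propane-1,3-diol, via hydroxy ketone 14 (not isolated), via regioisomeric hydroxy ketone 15 (not isolated)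
Conditions: RuCl(p-cymene)[(S,S)-TsDPEN] (2 mol %), HCO2H/Et3N (5:2), DMF, 40 °C
Reagents that add atoms: none
Why: Noyori–Ikariya asymmetric transfer hydrogenation of a 1,3-diaryl-1,3-diketone should give the anti-diol under catalyst control at both aryl ketones, the (S,S)-catalyst delivering (S)-aryl carbinols as it does for acetophenone, and it leaves the prenyl and chromene alkenes untouched; only the chromenyl carbinol (future C2) has to be enantiopure.

Step 9
Reactants: 16 (1S,3S)-1-(2,2-dimethyl-2H-chromen-6-yl)-3-[3-fluoro-4-(methoxymethoxy)-5-(3-methylbut-2-en-1-yl)phenyl]propane-1,3-diol; 17 1-bromo-3-methylbut-2-ene (prenyl bromide)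
Product: 21 (2S,4S)-2-(2,2-dimethyl-2H-chromen-6-yl)-7-(methoxymethoxy)-6,8-bis(3-methylbut-2-en-1-yl)-3,4-dihydro-2H-chromen-4-ol, via ortho-lithiated fluoroarene dialkoxide 18 (not isolated), via aryne dialkoxide 19 (not isolated), via 8-lithiochromanolate 20 (not isolated)
Conditions: LiTMP (4.5 equiv), THF, −78 → −30 °C; then CuBr·SMe2 (20 mol %), 17 (5 equiv), −78 → 0 °C; H2O
Reagents that add atoms: none
Why: Proposed new method: LiTMP forms the dilithium dialkoxide and then, assisted by the neighbouring C4 alkoxide and the ortho fluorine, removes the ring-A hydrogen at the future C8a (18); loss of LiF on warming gives the C8=C8a aryne 19, whose tethered C2 alkoxide adds in the ring plane to C8a and leaves an aryllithium at C8 (20), chelated by O1 and the C7 OMOM oxygen, which is prenylated at its α-carbon under Cu(I) catalysis. The closest known reaction types are ring closure of a tethered heteroatom nucleophile onto an aryne, anionic aryne cyclisation followed by electrophile quench of the new aryllithium, and copper-mediated prenylation of 2,6-dialkoxyaryllithiums; their union in one flask with an oxygen nucleophile is what is proposed. Ring C is closed by six-membered addition of the alkoxide across the aryne, the only closure open to the system, since the C4 alkoxide could only form a four-membered ring and attack at C8 would need a meta bridge. No stereocentre is created: C2 keeps its configuration because only its O–H bond is involved, and the C4 carbinol is a spectator. The step needs regioselective addition at C8a, secured by the tether and by inductive polarisation of the aryne by the adjacent C7 OMOM group (nucleophile distal, carbanion ortho to oxygen); it needs intramolecular rather than intermolecular capture of the aryne, secured by the non-nucleophilic amide base; and it needs α-selective prenylation, secured by copper.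

Step 10
Reactants: 21 (2S,4S)-2-(2,2-dimethyl-2H-chromen-6-yl)-7-(methoxymethoxy)-6,8-bis(3-methylbut-2-en-1-yl)-3,4-dihydro-2H-chromen-4-ol
Product: 22 (2S)-2-(2,2-dimethyl-2H-chromen-6-yl)-7-(methoxymethoxy)-6,8-bis(3-methylbut-2-en-1-yl)-2,3-dihydro-4H-chromen-4-one
Conditions: Dess–Martin periodinane, NaHCO3, CH2Cl2, 0 °C → rt
Reagents that add atoms: none
Why: Dess–Martin oxidation of the benzylic secondary alcohol under buffered, base-free conditions should give the chromanone without touching the alkenes and without opening the flavanone to the chalcone, so C2 is not scrambled.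

Step 11
Reactants: 22 (2S)-2-(2,2-dimethyl-2H-chromen-6-yl)-7-(methoxymethoxy)-6,8-bis(3-methylbut-2-en-1-yl)-2,3-dihydro-4H-chromen-4-one
Product: 23 (2S)-2-(2,2-dimethyl-2H-chromen-6-yl)-7-hydroxy-6,8-bis(3-methylbut-2-en-1-yl)-2,3-dihydro-4H-chromen-4-one (the target flavanone)
Conditions: 3 M HCl (aq), MeOH, 40 °C
Reagents that add atoms: none
Why: Acid-catalysed acetal exchange of the aryl MOM ether with methanol should free the C7 phenol under conditions mild enough to avoid cyclisation of the flanking prenyl groups and the base-mediated flavanone–chalcone equilibration that would racemise C2.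

**Compound list**

1 | methyl 4-hydroxybenzoate | COC(=O)c1ccc(O)cc1 | starting material
2 | 3-chloro-3-methylbut-1-yne | C#CC(C)(C)Cl | starting material
3 | methyl 4-[(2-methylbut-3-yn-2-yl)oxy]benzoate | COC(=O)c1ccc(OC(C)(C)C#C)cc1 | intermediate
4 | methyl 4-hydroxy-3-(3-methylbuta-1,2-dien-1-yl)benzoate | COC(=O)c1ccc(O)c(C=C=C(C)C)c1 | intermediate
5 | methyl (3Z)-3-(3-methylbut-2-en-1-ylidene)-4-oxocyclohexa-1,5-diene-1-carboxylate | O=C1C=CC(C(=O)OC)=C/C1=C/C=C(C)C | intermediate
6 | methyl 2,2-dimethyl-2H-chromene-6-carboxylate | COC(=O)c1ccc2OC(C)(C)C=Cc2c1 | intermediate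
7 | 1-(3-fluoro-4-hydroxyphenyl)ethan-1-one | CC(=O)c1ccc(O)c(F)c1 | starting material
8 | 1-{3-fluoro-4-[(2-methylbut-3-yn-2-yl)oxy]phenyl}ethan-1-one | CC(=O)c1ccc(OC(C)(C)C#C)c(F)c1 | intermediate
9 | 1-{3-fluoro-4-[(2-methylbut-3-en-2-yl)oxy]phenyl}ethan-1-one | CC(=O)c1ccc(OC(C)(C)C=C)c(F)c1 | intermediate
10 | 4-acetyl-2-fluoro-6-(3-methylbut-2-en-1-yl)cyclohexa-2,4-dien-1-one (racemic, transient) | CC(=O)C1=CC(CC=C(C)C)C(=O)C(F)=C1 | intermediate
11 | 1-[3-fluoro-4-hydroxy-5-(3-methylbut-2-en-1-yl)phenyl]ethan-1-one | CC(=O)c1cc(F)c(O)c(CC=C(C)C)c1 | intermediate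
12 | 1-[3-fluoro-4-(methoxymethoxy)-5-(3-methylbut-2-en-1-yl)phenyl]ethan-1-one | CC(=O)c1cc(F)c(OCOC)c(CC=C(C)C)c1 | intermediate
13 | 1-(2,2-dimethyl-2H-chromen-6-yl)-3-[3-fluoro-4-(methoxymethoxy)-5-(3-methylbut-2-en-1-yl)phenyl]propane-1,3-dione | O=C(CC(=O)c1ccc2OC(C)(C)C=Cc2c1)c1cc(F)c(OCOC)c(CC=C(C)C)c1 | intermediate
14 | (3S)-3-(2,2-dimethyl-2H-chromen-6-yl)-1-[3-fluoro-4-(methoxymethoxy)-5-(3-methylbut-2-en-1-yl)phenyl]-3-hydroxypropan-1-one | O=C(C[C@H](O)c1ccc2OC(C)(C)C=Cc2c1)c1cc(F)c(OCOC)c(CC=C(C)C)c1 | intermediate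
15 | (3S)-1-(2,2-dimethyl-2H-chromen-6-yl)-3-[3-fluoro-4-(methoxymethoxy)-5-(3-methylbut-2-en-1-yl)phenyl]-3-hydroxypropan-1-one | O=C(C[C@H](O)c1cc(F)c(OCOC)c(CC=C(C)C)c1)c1ccc2OC(C)(C)C=Cc2c1 | intermediate
16 | (1S,3S)-1-(2,2-dimethyl-2H-chromen-6-yl)-3-[3-fluoro-4-(methoxymethoxy)-5-(3-methylbut-2-en-1-yl)phenyl]propane-1,3-diol | O[C@H](c1cc(F)c(OCOC)c(CC=C(C)C)c1)C[C@H](O)c1ccc2OC(C)(C)C=Cc2c1 | intermediate
17 | 1-bromo-3-methylbut-2-ene (prenyl bromide) | CC(C)=CCBr | starting material
18 | dilithium (1S,3S)-1-(2,2-dimethyl-2H-chromen-6-yl)-3-[3-fluoro-2-lithio-4-(methoxymethoxy)-5-(3-methylbut-2-en-1-yl)phenyl]propane-1,3-diolate | [Li]O[C@H](c1cc(CC=C(C)C)c(OCOC)c(F)c1[Li])C[C@H](O[Li])c1ccc2OC(C)(C)C=Cc2c1 | intermediate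
19 | dilithium (1S,3S)-1-(2,2-dimethyl-2H-chromen-6-yl)-3-[2,3-didehydro-4-(methoxymethoxy)-5-(3-methylbut-2-en-1-yl)phenyl]propane-1,3-diolate (C8=C8a aryne) | [Li]O[C@H](C1=CC(CC=C(C)C)=C(OCOC)C#C1)C[C@H](O[Li])c1ccc2OC(C)(C)C=Cc2c1 | intermediate
20 | lithium (2S,4S)-2-(2,2-dimethyl-2H-chromen-6-yl)-8-lithio-7-(methoxymethoxy)-6-(3-methylbut-2-en-1-yl)-3,4-dihydro-2H-chromen-4-olate | CC(C)=CCc1cc2c(c([Li])c1OCOC)O[C@H](c1ccc3c(c1)C=CC(C)(C)O3)C[C@@H]2O[Li] | intermediate
21 | (2S,4S)-2-(2,2-dimethyl-2H-chromen-6-yl)-7-(methoxymethoxy)-6,8-bis(3-methylbut-2-en-1-yl)-3,4-dihydro-2H-chromen-4-ol | CC(C)=CCc1cc2c(c(CC=C(C)C)c1OCOC)O[C@H](c1ccc3c(c1)C=CC(C)(C)O3)C[C@@H]2O | intermediate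
22 | (2S)-2-(2,2-dimethyl-2H-chromen-6-yl)-7-(methoxymethoxy)-6,8-bis(3-methylbut-2-en-1-yl)-2,3-dihydro-4H-chromen-4-one | CC(C)=CCc1cc2c(c(CC=C(C)C)c1OCOC)O[C@H](c1ccc3c(c1)C=CC(C)(C)O3)CC2=O | intermediate
23 | (2S)-2-(2,2-dimethyl-2H-chromen-6-yl)-7-hydroxy-6,8-bis(3-methylbut-2-en-1-yl)-2,3-dihydro-4H-chromen-4-one (the target flavanone) | CC(C)=CCc1cc2c(c(CC=C(C)C)c1O)O[C@H](c1ccc3c(c1)C=CC(C)(C)O3)CC2=O | target

**Step count and risks**

Total steps: 11. Longest linear sequence: 9 steps (7 → 23 through steps 3–11).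

Steps most likely to fail:

1. Step 9 (proposed new method). Lithiation next to fluorine may be slow, so that metalation of the benzylic/allylic prenyl CH2 competes. The aryne may be captured intermolecularly by the amide or by the alkoxide of a second molecule. The C8 aryllithium may be protonated or may partition between C-, N- and O-prenylation. The fallback uses known chemistry, replaces the aryne by an ipso SNAr at a fluorine placed on C8a, and sets out from ester 6. Commercial 1-(2-fluoro-4-hydroxyphenyl)ethan-1-one would be brominated ortho to the hydroxyl and para to fluorine (NBS, MeCN) to give 1-(5-bromo-2-fluoro-4-hydroxyphenyl)ethan-1-one F1. Protection (MOMCl, i-Pr2NEt) would give 1-[5-bromo-2-fluoro-4-(methoxymethoxy)phenyl]ethan-1-one F2. Stille coupling with tributyl(3-methylbut-2-en-1-yl)stannane (Pd(PPh3)4, DMF, 90 °C) would give 1-[2-fluoro-4-(methoxymethoxy)-5-(3-methylbut-2-en-1-yl)phenyl]ethan-1-one F3. Claisen condensation of F3 with 6 (NaH, THF) would give 1-(2,2-dimethyl-2H-chromen-6-yl)-3-[2-fluoro-4-(methoxymethoxy)-5-(3-methylbut-2-en-1-yl)phenyl]propane-1,3-dione F4. Transfer hydrogenation as in step 8 would give (1S,3S)-1-(2,2-dimethyl-2H-chromen-6-yl)-3-[2-fluoro-4-(methoxymethoxy)-5-(3-methylbut-2-en-1-yl)phenyl]propane-1,3-diol F5. Intramolecular SNAr of the C2 alkoxide at the C–F carbon (KOt-Bu, THF, 65 °C) would close ring C through the same O1–C8a bond to give (2S,4S)-2-(2,2-dimethyl-2H-chromen-6-yl)-7-(methoxymethoxy)-6-(3-methylbut-2-en-1-yl)-3,4-dihydro-2H-chromen-4-ol F6. Directed ortho-lithiation of F6 at C8 between O1 and the OMOM group (n-BuLi, 2.2 equiv, THF, 0 °C) would form 20, and CuBr·SMe2/prenyl bromide would bring the route back at 21.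

2. Step 8. The intermediate β-hydroxy ketones may dehydrate to chalcones that are then reduced at C=C, the second reduction may stall, or enantiocontrol at the chromenyl carbinol may be eroded by the enolised diketone. The fallback sets the C2 centre by an aldol reaction instead and sets out from 12 and 6. Ester 6 would be reduced (LiAlH4, THF, 0 °C) to (2,2-dimethyl-2H-chromen-6-yl)methanol F7 and oxidised (MnO2, CH2Cl2) to 2,2-dimethyl-2H-chromene-6-carbaldehyde F8. An Ipc2BCl/Et3N boron aldol reaction of 12 with F8, using the reagent antipode that adds to the Si face of the aldehyde, would give hydroxy ketone 14. Evans–Saksena reduction (Me4NBH(OAc)3, MeCN/AcOH, −30 °C) would return the route at 16; the diastereoselectivity of this reduction is not critical because C4 is later oxidised.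

3. Step 5. The tertiary allyl aryl ether may fragment thermally with loss of isoprene to return phenol 7, or the ortho-prenylphenol may cyclise further at the temperature needed. The fallback installs the prenyl group by cross-coupling and sets out from 7. Bromination at the only free position ortho to the hydroxyl (NBS, MeCN) would give 1-(3-bromo-5-fluoro-4-hydroxyphenyl)ethan-1-one F9. Protection (MOMCl, i-Pr2NEt) would give 1-[3-bromo-5-fluoro-4-(methoxymethoxy)phenyl]ethan-1-one F10. Stille coupling with tributyl(3-methylbut-2-en-1-yl)stannane (Pd(PPh3)4, DMF, 90 °C) would return the route at 12.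

**Further compounds**

F1 | step 9 | 1-(5-bromo-2-fluoro-4-hydroxyphenyl)ethan-1-one | CC(=O)c1cc(Br)c(O)cc1F
F2 | step 9 | 1-[5-bromo-2-fluoro-4-(methoxymethoxy)phenyl]ethan-1-one | CC(=O)c1cc(Br)c(OCOC)cc1F
F3 | step 9 | 1-[2-fluoro-4-(methoxymethoxy)-5-(3-methylbut-2-en-1-yl)phenyl]ethan-1-one | CC(=O)c1cc(CC=C(C)C)c(OCOC)cc1F
F4 | step 9 | 1-(2,2-dimethyl-2H-chromen-6-yl)-3-[2-fluoro-4-(methoxymethoxy)-5-(3-methylbut-2-en-1-yl)phenyl]propane-1,3-dione | O=C(CC(=O)c1ccc2OC(C)(C)C=Cc2c1)c1cc(CC=C(C)C)c(OCOC)cc1F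
F5 | step 9 | (1S,3S)-1-(2,2-dimethyl-2H-chromen-6-yl)-3-[2-fluoro-4-(methoxymethoxy)-5-(3-methylbut-2-en-1-yl)phenyl]propane-1,3-diol | O[C@H](c1cc(CC=C(C)C)c(OCOC)cc1F)C[C@H](O)c1ccc2OC(C)(C)C=Cc2c1
F6 | step 9 | (2S,4S)-2-(2,2-dimethyl-2H-chromen-6-yl)-7-(methoxymethoxy)-6-(3-methylbut-2-en-1-yl)-3,4-dihydro-2H-chromen-4-ol | CC(C)=CCc1cc2c(cc1OCOC)O[C@H](c1ccc3c(c1)C=CC(C)(C)O3)C[C@@H]2O
F7 | step 8 | (2,2-dimethyl-2H-chromen-6-yl)methanol | OCc1ccc2OC(C)(C)C=Cc2c1
F8 | step 8 | 2,2-dimethyl-2H-chromene-6-carbaldehyde | O=Cc1ccc2OC(C)(C)C=Cc2c1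
F9 | step 5 | 1-(3-bromo-5-fluoro-4-hydroxyphenyl)ethan-1-one | CC(=O)c1cc(F)c(O)c(Br)c1
F10 | step 5 | 1-[3-bromo-5-fluoro-4-(methoxymethoxy)phenyl]ethan-1-one | CC(=O)c1cc(F)c(OCOC)c(Br)c1
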